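The furofuran (3,7-dioxabicyclo[3.3.0]octane) core is cut at both benzylic C–O bonds (C7–O, C7'–O) and then at C7'–C8' and C7–C8. The chain C9'–C8'–C8–C9 shared by the two tetrahydrofuran rings thereby becomes C5–C4–C3–C2 of a 5-menthyloxy-2(5H)-furanone. One operation adds a lithiated syringyl dithiane to C4 and traps the lactone enolate at C3 with a guaiacyl aldehyde, setting C8' and C8 from the single acetal stereocentre. The precursor is simply the (5S)-butenolide, an aryl dithiane and an aryl aldehyde with orthogonal phenol protection. Reduction, cationic double ring closure and an auxiliary-controlled glycolate syn aldol on the freed guaiacyl oxygen complete the threo side chain.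

Key step: step 5

Remark: lignan locants are used (C7–C9 guaiacyl half, C7'–C9' syringyl half, C7''–C9'' side chain); the benzylic carbinol centres of 12, 13 and 14 are carried as both epimers because step 8 ionises them.

Step 1
Reactants: 1 furfural
Product: 2 5-hydroxy-2(5H)-furanone (racemic)
Conditions: O2, rose bengal disodium salt (C20H2Cl4I4Na2O5, cat.), MeOH, visible light, rt
Reagents that add atoms: dioxygen O=O
Why: Dye-sensitised singlet-oxygen [4+2] photooxygenation of the furan gives an endoperoxide that methanol opens with loss of the formyl carbon as methyl formate, the standard route from furfural to the hydroxybutenolide; the acetal carbon is racemic here and is fixed in step 2.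

Step 2
Reactants: 2 5-hydroxy-2(5H)-furanone; 3 (+)-menthol
Product: 5 (5S)-5-(d-menthyloxy)-2(5H)-furanone, via C5-epimeric menthyl acetal mixture 4 (not isolated)
Conditions: camphor-10-sulfonic acid (cat.), toluene, reflux, Dean–Stark; crystallise from petroleum ether, −20 °C; mother liquor re-equilibrated with the same acid and recrystallised
Reagents that add atoms: none
Why: Acid-catalysed acetalisation (pseudo-ester formation) gives both C5 epimers, which interconvert under the acid, so crystallisation of the less soluble (5S) diastereomer with recycling of the mother liquor (crystallisation-induced diastereomer transformation) should deliver a single acetal configuration.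

Step 3
Reactants: 6 syringaldehyde
Product: 7 4-benzyloxy-3,5-dimethoxybenzaldehyde
Conditions: BnBr, K2CO3, DMF, 60 °C
Reagents that add atoms: benzyl bromide BrCc1ccccc1
Why: Williamson etherification of the acidic, flanked phenol is routine and gives a protecting group that survives organolithium, hydride, acid and palladium-catalysed deallylation later on.

Step 4
Reactants: 7 4-benzyloxy-3,5-dimethoxybenzaldehyde
Product: 8 2-(4-benzyloxy-3,5-dimethoxyphenyl)-1,3-dithiane
Conditions: HS(CH2)3SH, I2 (10 mol %), CH2Cl2, rt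
Reagents that add atoms: propane-1,3-dithiol SCCCS
Why: Iodine-catalysed dithioacetalisation of an aromatic aldehyde is mild enough to spare the hindered aryl benzyl ether, which a stoichiometric Lewis acid with thiol could cleave.

Step 5
Reactants: 8 2-(4-benzyloxy-3,5-dimethoxyphenyl)-1,3-dithiane; 5 (5S)-5-(d-menthyloxy)-2(5H)-furanone; 9 4-allyloxy-3-methoxybenzaldehyde
Product: 12 (3R,4S,5S)-Michael–aldol lactone (both C7 carbinol epimers), via 2-lithio-2-aryl-1,3-dithiane 10 (not isolated), via lithium lactone enolate 11 (not isolated)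
Conditions: n-BuLi, THF, −78 → −20 °C; 5, THF, −78 °C; then 9, −78 °C; sat. aq. NH4Cl at −78 °C
Reagents that add atoms: none
Why: The sulfur-stabilised anion 10 adds 1,4 to the butenolide at C4 (bond C7'–C8') and the lithium lactone enolate 11 so formed adds through C3 to aldehyde 9 (bond C8–C7). The closest known reaction type is the tandem conjugate addition–aldol of 2-lithio-2-aryl-1,3-dithianes to 5-alkoxy-2(5H)-furanones used for lignan lactones and furofurans. No ring closes in this step; the two tetrahydrofuran rings are closed from these same atoms in step 8, each by 5-exo capture of a benzylic cation. C4 (future C8') is set by attack anti to the C5 menthyloxy group and C3 (future C8) by aldehyde approach anti to the new, bulky C4 dithianyl group, while the carbinol carbon is deliberately left uncontrolled. The step needs 1,4- over 1,2-addition and trans,trans diastereoselection; the soft hindered nucleophile secures the first, the acetal substituent shielding one face of the butenolide secures the second, and the cold quench suppresses retro-aldol.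

Step 6
Reactants: 12 Michael–aldol lactone
Product: 13 (3R,4S,5S)-4-aroyl lactone (aryl ketone at C7')
Conditions: MeI (excess), CaCO3, MeCN–H2O (4:1), 45 °C
Reagents that add atoms: water O
Why: Alkylative dithiane hydrolysis (S-methylation, then hydrolysis of the sulfonium under carbonate buffering) unmasks the ketone without the thiophilic heavy-metal salts or oxidants that would attack the allyl ether, and the C4 centre, now alpha to the ketone, already sits in the favoured trans arrangement.

Step 7
Reactants: 13 4-aroyl lactone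
Product: 14 (2S,3S)-1,4-diaryl-2,3-bis(hydroxymethyl)butane-1,4-diol (C1/C4 epimer mixture)
Conditions: LiAlH4, THF, 0 °C → rt; H2O/aq. NaOH work-up
Reagents that add atoms: none
Why: Hydride reduction takes the ketone to the carbinol and the lactone acetal, through the ring-opened dialdehyde level, to the two primary alcohols with release of recoverable menthol; C8 and C8' are untouched and the new carbinol configuration is irrelevant.

Step 8
Reactants: 14 tetraol
Product: 15 (7R,7'R,8S,8'S)-furofuran with guaiacyl O-allyl and syringyl O-benzyl (both aryl groups exo)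
Conditions: camphor-10-sulfonic acid (5 mol %), CH2Cl2, 0 °C, short reaction time; quench with Et3N
Reagents that add atoms: none
Why: Acid-catalysed SN1 cyclodehydration ionises each 4-alkoxybenzylic carbinol and the primary hydroxyl on the other half of the chain captures the cation 5-exo (C7–O–C9' and C7'–O–C9), each aryl settling trans to the adjacent ring-fusion bond on the convex face, so both carbinol epimers should converge on the exo,exo isomer; any doubly benzylic C7–O–C7' ether formed in competition is expected to re-ionise readily and drain to the bicyclic diether, provided the exposure is kept brief to avoid exo/endo equilibration.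

Step 9
Reactants: 15 allyl/benzyl furofuran
Product: 16 furofuran guaiacyl phenol (syringyl O-benzyl retained)
Conditions: Pd(PPh3)4 (2 mol %), K2CO3, MeOH, rt
Reagents that add atoms: none
Why: Tsuji–Trost-type deallylation ionises only the allyl aryl ether to a π-allyl palladium complex that methanol intercepts, leaving the benzyl ether and the furofuran untouched and freeing the guaiacyl oxygen alone.

Step 10
Reactants: 17 (R)-4-benzyl-2-oxazolidinone; 18 bromoacetyl bromide
Product: 20 (R)-4-benzyl-3-(bromoacetyl)-2-oxazolidinone, via N-lithio oxazolidinone 19 (not isolated)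
Conditions: n-BuLi, THF, −78 °C; then BrCH2COBr, −78 °C
Reagents that add atoms: none
Why: N-acylation of the lithiated oxazolidinone occurs at the acyl bromide far faster than displacement of the alkyl bromide at −78 °C, a standard preparation of haloacetyl imides.

Step 11
Reactants: 16 furofuran guaiacyl phenol; 20 (R)-4-benzyl-3-(bromoacetyl)-2-oxazolidinone
Product: 21 furofuran guaiacyl aryloxyacetyl imide
Conditions: K2CO3, acetone, rt
Reagents that add atoms: none
Why: Williamson O-alkylation of the only free phenol by SN2 displacement of the activated alpha-bromo imide should outrun acyl transfer to the weakly nucleophilic phenoxide under mild carbonate conditions.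

Step 12
Reactants: 21 aryloxyacetyl imide; 22 4-benzyloxy-3-methoxybenzaldehyde
Product: 24 syn aldol imide with (2R,3S) side chain, via Z-dibutylboron enolate 23 (not isolated)
Conditions: Bu2BOTf, iPr2NEt, CH2Cl2, −78 → 0 °C; 22, −78 → 0 °C; pH 7 buffer, MeOH, 30% H2O2, 0 °C
Reagents that add atoms: none
Why: Evans boron syn aldol of a glycolate-type imide: the Z-boron enolate reacts through a closed Zimmerman–Traxler transition state on the enolate face opposite the auxiliary benzyl group, which with the (R)-auxiliary sets C8'' and C7'' syn in the sense that becomes (7''S,8''S) once C9'' is reduced.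

Step 13
Reactants: 24 syn aldol imide
Product: 25 (7''S,8''S)-triol-level side chain with both aryl benzyl ethers in place
Conditions: LiBH4, THF, H2O (1 equiv), 0 °C
Reagents that add atoms: none
Why: Reductive cleavage of the N-acyl oxazolidinone by borohydride converts the exocyclic carbonyl into the C9'' primary alcohol and releases the auxiliary without touching either new stereocentre (the C8'' descriptor changes from R to S only through the priority change).

Step 14
Reactants: 25 dibenzyl ether of the target
Product: 26 target CNP0255927.3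
Conditions: H2 (1 atm), 10% Pd/C, EtOAc, rt, stopped as soon as both benzyl ethers are gone
Reagents that add atoms: none
Why: Heterogeneous hydrogenolysis cleaves aryl benzyl ethers much faster than the dialkyl benzylic C–O bonds of the furofuran or the C7'' benzylic alcohol in neutral ethyl acetate, so short contact should free both phenols selectively.

Compound list
1 | furfural | O=Cc1ccco1 | starting material
2 | 5-hydroxy-2(5H)-furanone (racemic) | O=C1OC(O)C=C1 | intermediate
3 | (+)-menthol, (1S,2R,5S) | C[C@H]1CC[C@@H]([C@H](C1)O)C(C)C | starting material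
4 | 5-(d-menthyloxy)-2(5H)-furanone, mixture of C5 epimers | O=C1OC(O[C@H]2C[C@@H](C)CC[C@@H]2C(C)C)C=C1 | intermediate (not isolated)
5 | (5S)-5-(d-menthyloxy)-2(5H)-furanone | O=C1O[C@H](O[C@H]2C[C@@H](C)CC[C@@H]2C(C)C)C=C1 | intermediate
6 | syringaldehyde | COc1cc(C=O)cc(OC)c1O | starting material
7 | 4-benzyloxy-3,5-dimethoxybenzaldehyde | COc1cc(C=O)cc(OC)c1OCc1ccccc1 | intermediate
8 | 2-(4-benzyloxy-3,5-dimethoxyphenyl)-1,3-dithiane | COc1cc(C2SCCCS2)cc(OC)c1OCc1ccccc1 | intermediate
9 | 4-allyloxy-3-methoxybenzaldehyde | C=CCOc1ccc(C=O)cc1OC | starting material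
10 | 2-lithio-2-(4-benzyloxy-3,5-dimethoxyphenyl)-1,3-dithiane | [Li]C1(SCCCS1)c1cc(OC)c(OCc2ccccc2)c(OC)c1 | intermediate (not isolated)
11 | lithium enolate of the (4S,5S) conjugate adduct (dithianyl at C4 trans to menthyloxy at C5) | [Li]OC1=C[C@H](C2(SCCCS2)c2cc(OC)c(OCc3ccccc3)c(OC)c2)[C@@H](O[C@H]2C[C@@H](C)CC[C@@H]2C(C)C)O1 | intermediate (not isolated)
12 | (3R,4S,5S)-3-[(4-allyloxy-3-methoxyphenyl)(hydroxy)methyl]-4-[2-(4-benzyloxy-3,5-dimethoxyphenyl)-1,3-dithian-2-yl]-5-(d-menthyloxy)dihydrofuran-2(3H)-one, both carbinol epimers | O=C1O[C@H](O[C@H]2C[C@@H](C)CC[C@@H]2C(C)C)[C@@H](C2(SCCCS2)c2cc(OC)c(OCc3ccccc3)c(OC)c2)[C@@H]1C(O)c1ccc(OCC=C)c(OC)c1 | intermediate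
13 | (3R,4S,5S)-3-[(4-allyloxy-3-methoxyphenyl)(hydroxy)methyl]-4-(4-benzyloxy-3,5-dimethoxybenzoyl)-5-(d-menthyloxy)dihydrofuran-2(3H)-one | O=C1O[C@H](O[C@H]2C[C@@H](C)CC[C@@H]2C(C)C)[C@@H](C(=O)c2cc(OC)c(OCc3ccccc3)c(OC)c2)[C@@H]1C(O)c1ccc(OCC=C)c(OC)c1 | intermediate
14 | (2S,3S)-1-(4-allyloxy-3-methoxyphenyl)-4-(4-benzyloxy-3,5-dimethoxyphenyl)-2,3-bis(hydroxymethyl)butane-1,4-diol, C1/C4 epimers | OC[C@@H](C(O)c1cc(OC)c(OCc2ccccc2)c(OC)c1)[C@@H](CO)C(O)c1ccc(OCC=C)c(OC)c1 | intermediate
15 | (7R,7'R,8S,8'S)-7-(4-allyloxy-3-methoxyphenyl)-7'-(4-benzyloxy-3,5-dimethoxyphenyl)furofuran, both aryls exo | C=CCOc1ccc([C@@H]2OC[C@@H]3[C@H]2CO[C@H]3c2cc(OC)c(OCc4ccccc4)c(OC)c2)cc1OC | intermediate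
16 | (7R,7'R,8S,8'S)-furofuran with free guaiacyl phenol and syringyl O-benzyl | Oc1ccc([C@@H]2OC[C@@H]3[C@H]2CO[C@H]3c2cc(OC)c(OCc4ccccc4)c(OC)c2)cc1OC | intermediate
17 | (R)-4-benzyl-2-oxazolidinone | O=C1N[C@H](Cc2ccccc2)CO1 | starting material
18 | bromoacetyl bromide | BrCC(Br)=O | starting material
19 | N-lithio-(R)-4-benzyl-2-oxazolidinone | [Li]N1[C@H](Cc2ccccc2)COC1=O | intermediate (not isolated)
20 | (R)-4-benzyl-3-(bromoacetyl)-2-oxazolidinone | O=C1OC[C@@H](Cc2ccccc2)N1C(=O)CBr | intermediate
21 | (R)-4-benzyl-3-[(furofuran guaiacyl-oxy)acetyl]-2-oxazolidinone | O=C1OC[C@@H](Cc2ccccc2)N1C(=O)COc1ccc([C@@H]2OC[C@@H]3[C@H]2CO[C@H]3c2cc(OC)c(OCc4ccccc4)c(OC)c2)cc1OC | intermediate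
22 | 4-benzyloxy-3-methoxybenzaldehyde | COc1cc(C=O)ccc1OCc1ccccc1 | starting material
23 | Z-dibutylboron enolate of 21 | CCCCB(CCCC)O/C(=C\Oc1ccc([C@@H]2OC[C@@H]3[C@H]2CO[C@H]3c2cc(OC)c(OCc4ccccc4)c(OC)c2)cc1OC)N1[C@H](Cc2ccccc2)COC1=O | intermediate (not isolated)
24 | (4R)-4-benzyl-3-[(2R,3S)-3-(4-benzyloxy-3-methoxyphenyl)-3-hydroxy-2-(furofuran guaiacyl-oxy)propanoyl]-2-oxazolidinone (syn aldol) | COc1cc([C@H](O)[C@H](C(=O)N2[C@H](Cc3ccccc3)COC2=O)Oc2ccc([C@@H]3OC[C@@H]4[C@H]3CO[C@H]4c3cc(OC)c(OCc4ccccc4)c(OC)c3)cc2OC)ccc1OCc1ccccc1 | intermediate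
25 | (7''S,8''S)-threo aryl glycerol ether, 4''-O-benzyl and syringyl 4'-O-benzyl | COc1cc([C@H](O)[C@H](CO)Oc2ccc([C@@H]3OC[C@@H]4[C@H]3CO[C@H]4c3cc(OC)c(OCc4ccccc4)c(OC)c3)cc2OC)ccc1OCc1ccccc1 | intermediate
26 | CNP0255927.3, (7R,7'R,8S,8'S,7''S,8''S) | COc1cc([C@H](O)[C@H](CO)Oc2ccc([C@@H]3OC[C@@H]4[C@H]3CO[C@H]4c3cc(OC)c(O)c(OC)c3)cc2OC)ccc1O | target

Total step count: 14. Longest linear sequence: 11 steps (steps 1, 2, 5, 6, 7, 8, 9, 11, 12, 13, 14 from furfural); steps 3–4 and step 10 are side branches.

Steps most likely to fail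

Step 5. The one-pot sequence may suffer from incomplete or reversible trapping of the lithium enolate (proton transfer, retro-aldol on warming) or from contamination by 1,2-addition. The fallback separates the two bond formations. Setting out from 8 and 5, the conjugate addition is quenched cold with NH4Cl and the trans adduct, (4S,5S)-4-[2-(4-benzyloxy-3,5-dimethoxyphenyl)-1,3-dithian-2-yl]-5-(d-menthyloxy)dihydrofuran-2(3H)-one F1, is isolated and purified. Enolate 11 is then regenerated from F1 with LiN(iPr)2 in THF at −78 °C and treated with aldehyde 9 under aldol conditions optimised on their own, again with a cold quench. The sequence returns to the route at 12.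

Step 8. Under the acid, kinetic control may be lost (exo/endo scrambling at C7 and C7'), or a cation may be captured by the other benzylic hydroxyl (C7–O–C7' closure) when both carbinols ionise together. The fallback stages the two closures, setting out from 12.
- LiAlH4 (THF, 0 °C) reduces the lactone acetal with the dithiane still in place to the triol, (2S,3S)-2,3-bis(hydroxymethyl) dithianyl carbinol F2.
- Brief camphor-10-sulfonic acid treatment (CH2Cl2, 0 °C) can then close only the C7–O–C9' ring, giving the 2-aryl-3-(hydroxymethyl)-4-(2-aryl-dithianyl)tetrahydrofuran F3 with the aryl trans to the hydroxymethyl group.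
- MeI/CaCO3 in aqueous MeCN unmasks the aryl ketone F4, which is expected to rest largely as its cyclic hemiketal.
- NaBH4 in MeOH at 0 °C gives the C7' carbinol F5.
- A second short acid treatment closes the C7'–O–C9 ring through the single remaining benzylic cation, returning to the route at 15.

Step 11. The phenoxide may attack the imide carbonyl (acyl transfer with loss of the auxiliary), or the base may consume the bromoacetyl imide by self-condensation. The fallback builds the imide from the aryloxyacetic acid instead, setting out from 16.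
- Alkylation with methyl bromoacetate (K2CO3, acetone) gives the methyl aryloxyacetate F6.
- LiOH in THF–H2O gives the aryloxyacetic acid F7.
- Pivaloyl chloride and Et3N in THF at −20 °C give the mixed pivalic anhydride F8.
- Addition of the lithiated auxiliary 19 (from 17 and n-BuLi, −78 °C) acylates nitrogen at the less hindered carbonyl, returning to the route at 21.

Further compounds
F1 | step 5 | (4S,5S)-4-[2-(4-benzyloxy-3,5-dimethoxyphenyl)-1,3-dithian-2-yl]-5-(d-menthyloxy)dihydrofuran-2(3H)-one | O=C1C[C@H](C2(SCCCS2)c2cc(OC)c(OCc3ccccc3)c(OC)c2)[C@@H](O[C@H]2C[C@@H](C)CC[C@@H]2C(C)C)O1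
F2 | step 8 | (2S,3S)-2,3-bis(hydroxymethyl) triol with the syringyl dithiane intact, carbinol epimers | OC[C@@H](C1(SCCCS1)c1cc(OC)c(OCc2ccccc2)c(OC)c1)[C@@H](CO)C(O)c1ccc(OCC=C)c(OC)c1
F3 | step 8 | (7R,8S,8'S)-2-(4-allyloxy-3-methoxyphenyl)-3-(hydroxymethyl)-4-[2-(4-benzyloxy-3,5-dimethoxyphenyl)-1,3-dithian-2-yl]tetrahydrofuran | C=CCOc1ccc([C@@H]2OC[C@@H](C3(SCCCS3)c3cc(OC)c(OCc4ccccc4)c(OC)c3)[C@H]2CO)cc1OC
F4 | step 8 | (7R,8S,8'S)-2-(4-allyloxy-3-methoxyphenyl)-4-(4-benzyloxy-3,5-dimethoxybenzoyl)-3-(hydroxymethyl)tetrahydrofuran | C=CCOc1ccc([C@@H]2OC[C@@H](C(=O)c3cc(OC)c(OCc4ccccc4)c(OC)c3)[C@H]2CO)cc1OC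
F5 | step 8 | (7R,8S,8'S)-2-(4-allyloxy-3-methoxyphenyl)-4-[(4-benzyloxy-3,5-dimethoxyphenyl)(hydroxy)methyl]-3-(hydroxymethyl)tetrahydrofuran, carbinol epimers | C=CCOc1ccc([C@@H]2OC[C@@H](C(O)c3cc(OC)c(OCc4ccccc4)c(OC)c3)[C@H]2CO)cc1OC
F6 | step 11 | methyl (furofuran guaiacyl-oxy)acetate | COC(=O)COc1ccc([C@@H]2OC[C@@H]3[C@H]2CO[C@H]3c2cc(OC)c(OCc4ccccc4)c(OC)c2)cc1OC
F7 | step 11 | (furofuran guaiacyl-oxy)acetic acid | OC(=O)COc1ccc([C@@H]2OC[C@@H]3[C@H]2CO[C@H]3c2cc(OC)c(OCc4ccccc4)c(OC)c2)cc1OC
F8 | step 11 | mixed anhydride of F7 with pivalic acid | CC(C)(C)C(=O)OC(=O)COc1ccc([C@@H]2OC[C@@H]3[C@H]2CO[C@H]3c2cc(OC)c(OCc4ccccc4)c(OC)c2)cc1OC
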